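**Retrosynthetic overview**

1. The target is a depsidone: ring A (formyl-orsellinate type) and ring B (fused to a 2,2-dimethylchroman-4-one) are joined by the diaryl ether oxygen O5 and by the lactone C11(=O)–O10, which together close the central dioxepinone ring.
2. Key disconnection: the lactone C(=O)–O unit is taken out as CO2. It is inserted between ring A carbon C11a (held as C–Br, ortho to O5) and ring B carbon C9a (a C–H, ortho to the ether carbon C5a) by carboxylation and, in the same flask, oxidative lactonisation.
3. Enabling feature: ring B is 1,2,3,4-tetraoxygenated. Its two vicinal oxygens on C6 and C7 (the free phenol and the later chromanone oxygen) can be raised to an o-quinone, which makes C9a an enone β-carbon seven ring atoms away from the ring A carboxylate.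
4. The diaryl ether comes from SNAr of 5-methylpyrogallol acetonide on a 2-fluorobenzaldehyde, itself made by bromination and directed lithiation/formylation of 3-fluoro-5-methylanisole.
5. Ring order: rings A and B come from the starting materials; the dioxepinone ring forms in step 5; the chromanone ring forms in step 6 (Friedel–Crafts acylation/oxa-Michael); demethylation is last.

Key step: step 5

Remark: the target has no stereocentre, so no configuration has to be set; compounds 1, 4 and 13 are taken to be purchasable.

**Step 1**
Reactants: 1 3-fluoro-5-methylanisole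
Product: 2 2-bromo-1-fluoro-5-methoxy-3-methylbenzene
Conditions: NBS (1.05 equiv), MeCN, 0 °C → rt
Reagents that add atoms: N-bromosuccinimide, O=C1CCC(=O)N1Br
Why: Electrophilic aromatic bromination with NBS in MeCN should go para to OMe, a position that is also ortho to F and to CH3, so all directing effects converge.

**Step 2**
Reactants: 2 2-bromo-1-fluoro-5-methoxy-3-methylbenzene
Product: 3 3-bromo-2-fluoro-6-methoxy-4-methylbenzaldehyde
Conditions: LiN(iPr)2 (1.1 equiv), THF, −78 °C; DMF; aq. HCl
Reagents that add atoms: N,N-dimethylformamide, CN(C)C=O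
Why: Directed ortho-lithiation/formylation: the C–H flanked by F and OMe is the most acidic, the amide base leaves the C–Br bond alone, and −78 °C should keep the ortho-fluoro aryllithium from losing LiF.

**Step 3**
Reactants: 4 5-methylbenzene-1,2,3-triol (5-methylpyrogallol)
Product: 5 2,2,6-trimethyl-1,3-benzodioxol-4-ol
Conditions: 2,2-dimethoxypropane (1.2 equiv), p-TsOH (cat.), toluene, reflux with removal of MeOH
Reagents that add atoms: 2,2-dimethoxypropane, COC(C)(C)OC
Why: Acid-catalysed transketalisation closes the five-membered benzodioxole on two vicinal hydroxyls; the triol is symmetric, so only one mono-acetonide with one free terminal OH can form.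

**Step 4**
Reactants: 3 3-bromo-2-fluoro-6-methoxy-4-methylbenzaldehyde; 5 2,2,6-trimethyl-1,3-benzodioxol-4-ol
Product: 6 3-bromo-6-methoxy-4-methyl-2-[(2,2,6-trimethyl-1,3-benzodioxol-4-yl)oxy]benzaldehyde
Conditions: K2CO3 (1.5 equiv), DMF, 90 °C
Reagents that add atoms: none
Why: SNAr through a Meisenheimer complex: the fluoride ortho to the formyl group should be displaced by the phenoxide of 5, and because the neighbouring ring B oxygens are tied up in the acetonide the aryl group cannot migrate by a Smiles rearrangement.

**Step 5**
Reactants: 6 3-bromo-6-methoxy-4-methyl-2-[(2,2,6-trimethyl-1,3-benzodioxol-4-yl)oxy]benzaldehyde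
Product: 12 6,7-dihydroxy-3-methoxy-1,9-dimethyl-11-oxo-11H-dibenzo[b,e][1,4]dioxepine-4-carbaldehyde, via lithium amino alkoxide 7 (not isolated), via aryllithium 8 (not isolated), via lithium carboxylate 9 (not isolated), via catechol acid 10 (not isolated), via quinone acid 11 (not isolated)
Conditions: LiN(Me)CH2CH2NMe2 (1.1 equiv, from the diamine and n-BuLi), THF, −20 °C; t-BuLi (2.1 equiv), −78 °C; CO2 (dry gas), −78 → 0 °C; evaporate, TFA/H2O (9:1), rt; then NaIO4 (1.0 equiv), MeCN/aq. NaOAc–AcOH buffer (pH 5), 0 °C
Reagents that add atoms: carbon dioxide, O=C=O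
Why: Proposed new method: with the aldehyde masked in the flask as its lithium α-amino alkoxide, the only C–Br bond is exchanged by t-BuLi and the hindered aryllithium takes up CO2, which forms the C11–C11a bond (closest known type: halogen–lithium exchange/carboxylation of an aldehyde protected in situ as an α-amino alkoxide). Aqueous TFA then frees the aldehyde and the catechol, and NaIO4 oxidises the catechol to the o-quinone, in which the ring B C–H carbon next to the aryloxy carbon is the β-carbon of an enone held 1,2 to the ether oxygen. The carboxylate oxygen should add to this carbon (oxa-Michael, 7-endo-trig) and enolisation returns the aromatic catechol with the new O10–C9a bond; the closest known reactions are the oxidative lactonisation of dihydrocaffeic acids through their o-quinones and the Thiele–Winter acetoxylation of quinones, neither shown for the seven-membered ring of a depsidone. No stereocentre remains, since the aminal carbon of 7 to 9 is racemic and returns to the formyl group. The step needs site selectivity for the C–H β-carbon over the aryloxy-bearing ipso carbon and the methyl-bearing β-carbon: only the C–H adduct can tautomerise irreversibly to an arene, the other adducts can only revert, and apart from the ipso carbon no other position gives a ring of fewer than eight atoms. One equivalent of NaIO4 should suffice because 12, with an acyloxy group on the catechol ring, is harder to oxidise than 10.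

**Step 6**
Reactants: 12 6,7-dihydroxy-3-methoxy-1,9-dimethyl-11-oxo-11H-dibenzo[b,e][1,4]dioxepine-4-carbaldehyde; 13 3-methylbut-2-enoic acid
Product: 14 O-methyl ether of the target (as 12, but with the C7 oxygen and C8 joined through O–C(CH3)2–CH2–C(=O) to a 2,2-dimethylchroman-4-one ring)
Conditions: 13 (3 equiv), P2O5/MeSO3H (1:10 w/w), 60 °C
Reagents that add atoms: none
Why: Friedel–Crafts acylation/oxa-Michael annulation, the standard route to 2,2-dimethylchroman-4-ones: the acylium ion should attack C8, the only free position of ring B (ortho to the C7 hydroxyl, para to the aryloxy oxygen), and the C7 hydroxyl then closes the pyranone ring by 6-endo-trig conjugate addition.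

**Step 7**
Reactants: 14 O-methyl ether of the target
Product: 15 CNP0271978.0 (target)
Conditions: BCl3 (3 equiv), CH2Cl2, −78 → 0 °C; aq. work-up
Reagents that add atoms: none
Why: Chelation-controlled Lewis acid demethylation: BCl3 held between the formyl oxygen and the ortho methoxy oxygen should cleave only this O–CH3 bond, while the aryl lactone, the chromanone and the diaryl ether should survive at low temperature.

**Compound list**

1 | 3-fluoro-5-methylanisole | COc1cc(C)cc(F)c1 | starting material
2 | 2-bromo-1-fluoro-5-methoxy-3-methylbenzene | COc1cc(C)c(Br)c(F)c1 | intermediate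
3 | 3-bromo-2-fluoro-6-methoxy-4-methylbenzaldehyde | COc1cc(C)c(Br)c(F)c1C=O | intermediate
4 | 5-methylbenzene-1,2,3-triol (5-methylpyrogallol) | Cc1cc(O)c(O)c(O)c1 | starting material
5 | 2,2,6-trimethyl-1,3-benzodioxol-4-ol | Cc1cc(O)c2OC(C)(C)Oc2c1 | intermediate
6 | 3-bromo-6-methoxy-4-methyl-2-[(2,2,6-trimethyl-1,3-benzodioxol-4-yl)oxy]benzaldehyde | COc1cc(C)c(Br)c(Oc2cc(C)cc3OC(C)(C)Oc23)c1C=O | intermediate
7 | lithium α-amino alkoxide of 6 (LiN(Me)CH2CH2NMe2 added to the formyl carbon; racemic) | COc1cc(C)c(Br)c(Oc2cc(C)cc3OC(C)(C)Oc23)c1C(O[Li])N(C)CCN(C)C | intermediate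
8 | aryllithium from 7 (Li in place of Br; racemic) | COc1cc(C)c([Li])c(Oc2cc(C)cc3OC(C)(C)Oc23)c1C(O[Li])N(C)CCN(C)C | intermediate
9 | lithium carboxylate from 8 and CO2 (racemic) | COc1cc(C)c(C(=O)O[Li])c(Oc2cc(C)cc3OC(C)(C)Oc23)c1C(O[Li])N(C)CCN(C)C | intermediate
10 | 2-(2,3-dihydroxy-5-methylphenoxy)-3-formyl-4-methoxy-6-methylbenzoic acid | COc1cc(C)c(C(O)=O)c(Oc2cc(C)cc(O)c2O)c1C=O | intermediate
11 | 3-formyl-4-methoxy-6-methyl-2-[(3-methyl-5,6-dioxocyclohexa-1,3-dien-1-yl)oxy]benzoic acid | COc1cc(C)c(C(O)=O)c(OC2=CC(C)=CC(=O)C2=O)c1C=O | intermediate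
12 | 6,7-dihydroxy-3-methoxy-1,9-dimethyl-11-oxo-11H-dibenzo[b,e][1,4]dioxepine-4-carbaldehyde | COc1cc(C)c2C(=O)Oc3c(C)cc(O)c(O)c3Oc2c1C=O | intermediate
13 | 3-methylbut-2-enoic acid | CC(C)=CC(O)=O | starting material
14 | O-methyl ether of the target (ring A OMe in place of OH) | COc1cc(C)c2C(=O)Oc3c(C)c4C(=O)CC(C)(C)Oc4c(O)c3Oc2c1C=O | intermediate
15 | CNP0271978.0 | Cc1cc(O)c(C=O)c2c1C(=O)Oc1c(C)c3c(c(O)c1O2)OC(C)(C)CC3=O | target

**Step count and risks**

Total steps: 7. Longest linear sequence: 6 (steps 1, 2, 4, 5, 6, 7).

Steps most likely to fail: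

1. Step 5. The carboxylate may attack the aryloxy-bearing ipso carbon of the quinone and expel the ring A phenoxide, an acyl transfer that would scramble the ester and ether positions. The quinone may also decay (tautomerisation to a quinone methide, addition of water) before the seven-membered ring closes. The fallback sets out from 6 and forms the C–O bond by copper-catalysed coupling at a pre-halogenated carbon instead of by quinone addition. Compound 6 would be carboxylated as in step 5 (in situ amino alkoxide, t-BuLi, CO2) but worked up with aqueous citric acid so that the acetonide stays on, to give 3-formyl-4-methoxy-6-methyl-2-[(2,2,6-trimethyl-1,3-benzodioxol-4-yl)oxy]benzoic acid F1. NBS in MeCN should then brominate ring B para to the dioxole oxygen, at the C–H next to the aryloxy carbon (ring A is deactivated by CHO and CO2H), to give 2-[(5-bromo-2,2,6-trimethyl-1,3-benzodioxol-4-yl)oxy]-3-formyl-4-methoxy-6-methylbenzoic acid F2. CuI, 1,10-phenanthroline and Cs2CO3 in DMF at 110 °C should close the lactone by Ullmann-type O-arylation of the carboxylate to the acetonide-protected depsidone F3, and aqueous TFA would free the catechol and return to the route at 12.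

2. Step 6. In the strong acid the free aldehyde may condense with the electron-rich catechol ring of a second molecule in competition with acylation, or acylation may stop at the phenol ester. The fallback sets out from 12 and masks the aldehyde with an acid-stable group. Ethane-1,2-dithiol and BF3·OEt2 in CH2Cl2 should convert 12 into the 1,3-dithiolane of 12 F4. The annulation with 13 in P2O5/MeSO3H would then give the 1,3-dithiolane of 14 F5, and Hg(ClO4)2 with CaCO3 in aqueous THF would release the aldehyde and return to the route at 14.

3. Step 2. The ortho-fluoro aryllithium may lose LiF to an aryne, or bromine may migrate, before DMF traps the anion. The fallback sets out from 1 and inverts the order so that no bromo-fluoro aryllithium is needed. Compound 1 would be lithiated with n-BuLi between F and OMe (THF, −78 °C) and formylated with DMF to 2-fluoro-6-methoxy-4-methylbenzaldehyde F6. Bromination of F6 with NBS in MeCN/TFA should go para to OMe (also meta to CHO and ortho to F and CH3) and return to the route at 3.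

**Further compounds**

F1 | step 5 | 3-formyl-4-methoxy-6-methyl-2-[(2,2,6-trimethyl-1,3-benzodioxol-4-yl)oxy]benzoic acid | COc1cc(C)c(C(O)=O)c(Oc2cc(C)cc3OC(C)(C)Oc23)c1C=O
F2 | step 5 | 2-[(5-bromo-2,2,6-trimethyl-1,3-benzodioxol-4-yl)oxy]-3-formyl-4-methoxy-6-methylbenzoic acid | COc1cc(C)c(C(O)=O)c(Oc2c(Br)c(C)cc3OC(C)(C)Oc23)c1C=O
F3 | step 5 | acetonide-protected depsidone (12 with the C6 and C7 oxygens bridged by C(CH3)2) | COc1cc(C)c2C(=O)Oc3c(C)cc4OC(C)(C)Oc4c3Oc2c1C=O
F4 | step 6 | 1,3-dithiolane of 12 (formyl carbon as 1,3-dithiolan-2-yl) | COc1cc(C)c2C(=O)Oc3c(C)cc(O)c(O)c3Oc2c1C1SCCS1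
F5 | step 6 | 1,3-dithiolane of 14 (formyl carbon as 1,3-dithiolan-2-yl) | COc1cc(C)c2C(=O)Oc3c(C)c4C(=O)CC(C)(C)Oc4c(O)c3Oc2c1C1SCCS1
F6 | step 2 | 2-fluoro-6-methoxy-4-methylbenzaldehyde | COc1cc(C)cc(F)c1C=O
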